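**Retrosynthetic overview**

1. Numbering used throughout: C1 = carboxyl carbon, C2 = methyl-bearing α-carbon, the 1,2-dioxane is O1–O2–C3–C4–C5–C6, and the chain runs on from C7. The strategy rests on one feature: C3–C8, the C6 methyl and the oxygen-bearing quaternary C6 are the skeleton of linalool (vinyl group = C7–C8, prenyl arm = C5–C4–C3).
2. C1 acid ⇐ primary silyl ether; C8–C9 ⇐ nickel-catalysed reductive coupling of a C8 iodide with the (E)-alkenyl iodide C9–C20, made from geranyl bromide by propargylation and carboalumination–iodination.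
3. The only ring, the 1,2-dioxane, is closed late by forming O1–C6: the C3 hydroperoxide opens the linalool-derived 2-methyl-2-alkyloxetane at C6 with inversion and releases C8–OH.
4. C2 and C3 ⇐ Evans syn-aldol of the oxetane aldehyde with a propanoyl oxazolidinone; the aldol C3–OH becomes C3–OOH with inversion through its mesylate.
5. Oxetane ⇐ (S)-linalool by hydroboration of the vinyl group and 4-exo-tet etherification (C6–O bond kept), then ozonolysis of the prenyl alkene to the C3 aldehyde.

Key step: step 11

Assumption: (S)-(+)-linalool is taken as purchasable in high enantiomeric purity; its ee passes unchanged into C6, so lower-grade material would have to be enriched before use.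

**Route**

Step 1
Reactants: 1 (S)-(+)-linalool
Product: 3 (3S)-3,7-dimethyloct-6-ene-1,3-diol, via B-alkyl-9-BBN adduct 2 (not isolated)
Conditions: 9-BBN (2.2 equiv), THF, 0 °C → rt; then 3 M NaOH, 30% H2O2, 0 °C → rt
Reagents that add atoms: hydrogen peroxide, OO
Why: Brown hydroboration–oxidation: the bulky borane adds only to the monosubstituted C7=C8 alkene with boron on terminal C8 and leaves the trisubstituted alkene alone; the carbinol carbon (future C6) is not touched, its descriptor changing (S in 1, R in 2, S in 3) only through CIP priorities.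

Step 2
Reactants: 3 (3S)-3,7-dimethyloct-6-ene-1,3-diol
Product: 5 (2S)-2-methyl-2-(4-methylpent-3-en-1-yl)oxetane, via monotosylate 4 (not isolated)
Conditions: n-BuLi (1.0 equiv), THF, 0 °C; TsCl (1.0 equiv), 0 °C → rt; n-BuLi (1.05 equiv), 0 → 60 °C
Reagents that add atoms: none
Why: One-pot sulfonylation and intramolecular Williamson etherification: the primary lithium alkoxide is tosylated preferentially and the tertiary alkoxide then displaces the C8 tosylate in a 4-exo-tet closure; the tertiary C6–O bond is never broken, so the linalool configuration is retained.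

Step 3
Reactants: 5 (2S)-2-methyl-2-(4-methylpent-3-en-1-yl)oxetane
Product: 7 3-[(2S)-2-methyloxetan-2-yl]propanal, via ozonide 6 (not isolated)
Conditions: O3, CH2Cl2, −78 °C; then PPh3, −78 °C → rt
Reagents that add atoms: ozone, [O-][O+]=O
Why: Criegee ozonolysis of the only C=C bond and phosphine reduction of the ozonide give the C3 aldehyde; the oxetane ether is inert to ozone and to PPh3, and the volatile aldehyde is used promptly.

Step 4
Reactants: 7 3-[(2S)-2-methyloxetan-2-yl]propanal; 8 (4S)-4-benzyl-3-propanoyl-1,3-oxazolidin-2-one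
Product: 11 (4S)-4-benzyl-3-[(2S,3R)-3-hydroxy-2-methyl-5-[(2S)-2-methyloxetan-2-yl]pentanoyl]-1,3-oxazolidin-2-one, via Z-boron enolate 9 (not isolated), via boron aldolate 10 (not isolated)
Conditions: 8 (1.2 equiv), Bu2BOTf (1.2 equiv), iPr2NEt (1.4 equiv), CH2Cl2, 0 °C; 7, −78 → 0 °C; then pH 7 buffer, MeOH, 30% H2O2, 0 °C
Reagents that add atoms: none
Why: Evans syn-aldol: soft enolisation gives the Z-boron enolate, which reacts through a closed Zimmerman–Traxler chair in which the (S)-benzyl auxiliary shields one enolate face, setting C2 (S) and C3 (R) as the Evans-syn pair; boron is tied up in enolate and aldolate and the amine is in excess, so the acid-sensitive oxetane should survive.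

Step 5
Reactants: 11 (4S)-4-benzyl-3-[(2S,3R)-3-hydroxy-2-methyl-5-[(2S)-2-methyloxetan-2-yl]pentanoyl]-1,3-oxazolidin-2-one
Product: 12 (2R,3R)-2-methyl-5-[(2S)-2-methyloxetan-2-yl]pentane-1,3-diol
Conditions: LiBH4, MeOH (1 equiv), THF, 0 °C
Reagents that add atoms: none
Why: Reductive removal of the auxiliary: borohydride attacks the exocyclic imide carbonyl and takes C1 to the primary alcohol without enolising C2 or opening the oxetane; the descriptor at C2 changes from S to R by priority only.

Step 6
Reactants: 12 (2R,3R)-2-methyl-5-[(2S)-2-methyloxetan-2-yl]pentane-1,3-diol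
Product: 13 (3R,4R)-5-[tert-butyl(diphenyl)silyl]oxy-4-methyl-1-[(2S)-2-methyloxetan-2-yl]pentan-3-ol
Conditions: TBDPSCl (1.05 equiv), imidazole, CH2Cl2, 0 °C
Reagents that add atoms: tert-butyl(chloro)diphenylsilane, CC(C)(C)[Si](Cl)(c1ccccc1)c1ccccc1
Why: Selective silylation: the bulky silyl chloride reacts with the primary C1 hydroxyl much faster than with the flanked secondary C3 hydroxyl.

Step 7
Reactants: 13 (3R,4R)-5-[tert-butyl(diphenyl)silyl]oxy-4-methyl-1-[(2S)-2-methyloxetan-2-yl]pentan-3-ol
Product: 14 (3R,4R)-5-[tert-butyl(diphenyl)silyl]oxy-4-methyl-1-[(2S)-2-methyloxetan-2-yl]pentan-3-yl methanesulfonate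
Conditions: MsCl, Et3N, CH2Cl2, 0 °C
Reagents that add atoms: methanesulfonyl chloride, CS(=O)(=O)Cl
Why: O-sulfonylation forms only an S–O bond, so C3 keeps its R configuration and becomes an SN2 electrophile.

Step 8
Reactants: 15 2,3-dimethylbut-2-ene
Product: 16 2-hydroperoxy-2-methoxypropane
Conditions: O3, MeOH/CH2Cl2 (1:4), −78 °C; concentrated cold behind a shield and kept as a solution
Reagents that add atoms: ozone, [O-][O+]=O; methanol, CO
Why: Ozonolysis in methanol: the primary ozonide fragments to acetone and acetone carbonyl oxide, which methanol traps as the α-methoxy hydroperoxide; the symmetrical alkene gives one peroxide and only acetone beside it.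

Step 9
Reactants: 14 (3R,4R)-5-[tert-butyl(diphenyl)silyl]oxy-4-methyl-1-[(2S)-2-methyloxetan-2-yl]pentan-3-yl methanesulfonate; 16 2-hydroperoxy-2-methoxypropane
Product: 17 tert-butyl-[(2R,3S)-3-(2-methoxypropan-2-ylperoxy)-2-methyl-5-[(2S)-2-methyloxetan-2-yl]pentoxy]-diphenylsilane
Conditions: 16 (3 equiv), CsOH·H2O (2.5 equiv), DMF, 0 °C → rt
Reagents that add atoms: none
Why: SN2 alkylation of a protected hydroperoxide: the caesium peroxide of 16 is an α-effect nucleophile of low basicity that displaces the secondary mesylate with inversion (3R to 3S), and its ketal cap prevents a second alkylation; the silyl ether and the oxetane tolerate the basic medium.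

Step 10
Reactants: 17 tert-butyl-[(2R,3S)-3-(2-methoxypropan-2-ylperoxy)-2-methyl-5-[(2S)-2-methyloxetan-2-yl]pentoxy]-diphenylsilane
Product: 18 tert-butyl-[(2R,3S)-3-hydroperoxy-2-methyl-5-[(2S)-2-methyloxetan-2-yl]pentoxy]-diphenylsilane
Conditions: AcOH/THF/H2O (4:2:1), 0 °C → rt
Reagents that add atoms: none
Why: Mild acid hydrolysis of the mixed peroxyketal through its oxocarbenium ion frees the hydroperoxide without touching C3; aqueous acetic acid should be too weak to open the 2,2-dialkyloxetane or cleave the TBDPS ether in the short time needed.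

Step 11
Reactants: 18 tert-butyl-[(2R,3S)-3-hydroperoxy-2-methyl-5-[(2S)-2-methyloxetan-2-yl]pentoxy]-diphenylsilane
Product: 19 2-[(3R,6S)-6-[(2R)-1-[tert-butyl(diphenyl)silyl]oxypropan-2-yl]-3-methyl-1,2-dioxan-3-yl]ethanol
Conditions: Yb(OTf)3 (0.2 equiv), Et2O/CH2Cl2, 0 °C → rt
Reagents that add atoms: none
Why: The ytterbium cation binds the oxetane oxygen and polarises the strained tertiary C6–O bond, and the terminal oxygen of the C3 hydroperoxide attacks C6 from the face opposite the leaving oxygen, so that O1–C6 forms as the oxetane bond breaks and C8 is released as a primary alcohol. The closest known reaction type is the Lewis-acid-promoted intramolecular opening of oxetanes by hydroperoxides to give 1,2-dioxolanes and 1,2-dioxanes. The one ring closed, the 1,2-dioxane O1–O2–C3–C4–C5–C6, forms in a 6-exo-tet mode because the breaking C6–O bond lies outside the new ring. The one new stereocentre, C6, is set by the substrate: the configuration carried from linalool is inverted stereospecifically (S in 18, R in 19 with unchanged priorities), while C2 and C3 are spectators. Two selectivities are needed: attack at tertiary C6 and not at primary C8, secured by ring size (attack at C8 would need an eight-membered ring) and by the larger positive charge at the tertiary carbon; and inversion without a free cation, favoured by the mild lanthanide triflate, low temperature, a weakly ionising solvent, the lower ionisation tendency of an oxetane compared with an epoxide, and the tethered nucleophile.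

Step 12
Reactants: 19 2-[(3R,6S)-6-[(2R)-1-[tert-butyl(diphenyl)silyl]oxypropan-2-yl]-3-methyl-1,2-dioxan-3-yl]ethanol
Product: 20 tert-butyl-[(2R)-2-[(3S,6R)-6-(2-iodoethyl)-6-methyl-1,2-dioxan-3-yl]propoxy]-diphenylsilane
Conditions: PPh3 and I2 premixed, imidazole, CH2Cl2, 0 °C; then 19
Reagents that add atoms: iodine, II
Why: Appel-type (Garegg–Samuelsson) iodination: the alkoxyphosphonium of the primary C8 alcohol is displaced by iodide; premixing leaves no free phosphine to reduce the dialkyl peroxide, and no stereocentre is involved.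

Step 13
Reactants: 21 geranyl bromide
Product: 22 trimethyl-[(5E)-6,10-dimethylundeca-5,9-dien-1-ynyl]silane
Conditions: 1-(trimethylsilyl)propyne, n-BuLi, THF, −78 °C; then 21, −78 → 0 °C
Reagents that add atoms: 1-(trimethylsilyl)propyne, CC#C[Si](C)(C)C
Why: SN2 alkylation of the propargylic lithium reagent at the primary allylic bromide; the silyl group blocks the alkyne terminus and favours propargyl over allenyl coupling, and the E alkene of the geranyl unit is untouched.

Step 14
Reactants: 22 trimethyl-[(5E)-6,10-dimethylundeca-5,9-dien-1-ynyl]silane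
Product: 23 (5E)-6,10-dimethylundeca-5,9-dien-1-yne
Conditions: K2CO3 (cat.), MeOH, rt
Reagents that add atoms: none
Why: Base-catalysed methanolysis of the alkynyl C–Si bond frees the terminal alkyne; nothing else in 22 reacts.

Step 15
Reactants: 23 (5E)-6,10-dimethylundeca-5,9-dien-1-yne
Product: 25 (1E,5E)-1-iodo-2,6,10-trimethylundeca-1,5,9-triene, via alkenylalane 24 (not isolated)
Conditions: AlMe3 (2.0 equiv), Cp2ZrCl2 (0.25 equiv), CH2Cl2, 0 °C → rt; then I2, THF, −30 → 0 °C
Reagents that add atoms: trimethylaluminium, C[Al](C)C; iodine, II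
Why: Negishi zirconium-catalysed carboalumination: syn addition of Me–Al across the terminal alkyne puts aluminium on the terminal carbon (C9) and the new methyl on C10, and iodinolysis of the C–Al bond with retention gives the E-alkenyl iodide; the trisubstituted alkenes do not react.

Step 16
Reactants: 20 tert-butyl-[(2R)-2-[(3S,6R)-6-(2-iodoethyl)-6-methyl-1,2-dioxan-3-yl]propoxy]-diphenylsilane; 25 (1E,5E)-1-iodo-2,6,10-trimethylundeca-1,5,9-triene
Product: 26 tert-butyl-[(2R)-2-[(3S,6S)-6-methyl-6-[(3E,7E)-4,8,12-trimethyltrideca-3,7,11-trienyl]-1,2-dioxan-3-yl]propoxy]-diphenylsilane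
Conditions: NiCl2(dme) (10 mol%), 4,4′-di-tert-butyl-2,2′-bipyridine (12 mol%), Mn powder (3 equiv), 25 (1.5 equiv), DMA, 0 °C → rt
Reagents that add atoms: none
Why: Nickel-catalysed reductive cross-electrophile coupling: zerovalent nickel formed by Mn inserts into the alkenyl C–I bond, the primary radical from iodide 20 is captured at nickel and reductive elimination forms C8–C9 with retention of the E geometry; no organometallic nucleophile, phosphine or base is present, which should let the O–O bond and the silyl ether survive (the C6 descriptor changes from R to S by priority only).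

Step 17
Reactants: 26 tert-butyl-[(2R)-2-[(3S,6S)-6-methyl-6-[(3E,7E)-4,8,12-trimethyltrideca-3,7,11-trienyl]-1,2-dioxan-3-yl]propoxy]-diphenylsilane
Product: 27 (2R)-2-[(3S,6S)-6-methyl-6-[(3E,7E)-4,8,12-trimethyltrideca-3,7,11-trienyl]-1,2-dioxan-3-yl]propan-1-ol
Conditions: Bu4NF, AcOH (1:1), THF, 0 °C → rt
Reagents that add atoms: none
Why: Fluoride-mediated Si–O cleavage; buffering with acetic acid suppresses base-induced Kornblum–DeLaMare fragmentation at the C3–H of the peroxide.

Step 18
Reactants: 27 (2R)-2-[(3S,6S)-6-methyl-6-[(3E,7E)-4,8,12-trimethyltrideca-3,7,11-trienyl]-1,2-dioxan-3-yl]propan-1-ol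
Product: 28 (2S)-2-[(3S,6S)-6-methyl-6-[(3E,7E)-4,8,12-trimethyltrideca-3,7,11-trienyl]-1,2-dioxan-3-yl]propanal
Conditions: Dess–Martin periodinane, NaHCO3, CH2Cl2, 0 °C → rt; used at once
Reagents that add atoms: none
Why: Dess–Martin oxidation under bicarbonate buffer is near neutral and should spare the peroxide, the alkenes and the epimerisable C2 (descriptor R to S by priority only).

Step 19
Reactants: 28 (2S)-2-[(3S,6S)-6-methyl-6-[(3E,7E)-4,8,12-trimethyltrideca-3,7,11-trienyl]-1,2-dioxan-3-yl]propanal
Product: 29 (2S)-2-[(3S,6S)-6-methyl-6-[(3E,7E)-4,8,12-trimethyltrideca-3,7,11-trienyl]-1,2-dioxan-3-yl]propanoic acid (CNP0179915.1)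
Conditions: NaClO2, NaH2PO4, 2-methylbut-2-ene (excess), t-BuOH/H2O, 0 °C → rt
Reagents that add atoms: sodium chlorite, [Na+].[O-]Cl=O
Why: Pinnick (Lindgren) oxidation: chlorous acid oxidises only the aldehyde, the alkene scavenger traps HOCl so that the three trisubstituted alkenes are not chlorinated, and the mildly acidic buffer avoids epimerisation at C2 and β-elimination of the peroxide.

**Compound list**

1 | (S)-(+)-linalool | C=C[C@](O)(C)CCC=C(C)C | starting material
2 | B-[(3R)-3-hydroxy-3,7-dimethyloct-6-en-1-yl]-9-borabicyclo[3.3.1]nonane (same spatial arrangement as 1) | CC(C)=CCC[C@](C)(O)CCB1C2CCCC1CCC2 | intermediate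
3 | (3S)-3,7-dimethyloct-6-ene-1,3-diol | OCC[C@](O)(C)CCC=C(C)C | intermediate
4 | (3S)-3-hydroxy-3,7-dimethyloct-6-en-1-yl 4-methylbenzenesulfonate | Cc1ccc(cc1)S(=O)(=O)OCC[C@](O)(C)CCC=C(C)C | intermediate
5 | (2S)-2-methyl-2-(4-methylpent-3-en-1-yl)oxetane | C[C@@]1(CCO1)CCC=C(C)C | intermediate
6 | 3,3-dimethyl-5-[2-[(2S)-2-methyloxetan-2-yl]ethyl]-1,2,4-trioxolane | C[C@@]1(CCO1)CCC2OOC(C)(C)O2 | intermediate
7 | 3-[(2S)-2-methyloxetan-2-yl]propanal | C[C@@]1(CCO1)CCC=O | intermediate
8 | (4S)-4-benzyl-3-propanoyl-1,3-oxazolidin-2-one | CCC(=O)N1[C@@H](Cc2ccccc2)COC1=O | starting material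
9 | (4S)-4-benzyl-3-[(Z)-1-(dibutylboranyloxy)prop-1-enyl]-1,3-oxazolidin-2-one | C/C=C(\OB(CCCC)CCCC)N1[C@@H](Cc2ccccc2)COC1=O | intermediate
10 | (4S)-4-benzyl-3-[(2S,3R)-3-(dibutylboranyloxy)-2-methyl-5-[(2S)-2-methyloxetan-2-yl]pentanoyl]-1,3-oxazolidin-2-one | C[C@@]1(CCO1)CC[C@H]([C@H](C)C(=O)N2[C@@H](Cc3ccccc3)COC2=O)OB(CCCC)CCCC | intermediate
11 | (4S)-4-benzyl-3-[(2S,3R)-3-hydroxy-2-methyl-5-[(2S)-2-methyloxetan-2-yl]pentanoyl]-1,3-oxazolidin-2-one | C[C@@]1(CCO1)CC[C@H]([C@H](C)C(=O)N2[C@@H](Cc3ccccc3)COC2=O)O | intermediate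
12 | (2R,3R)-2-methyl-5-[(2S)-2-methyloxetan-2-yl]pentane-1,3-diol | C[C@@]1(CCO1)CC[C@H]([C@H](C)CO)O | intermediate
13 | (3R,4R)-5-[tert-butyl(diphenyl)silyl]oxy-4-methyl-1-[(2S)-2-methyloxetan-2-yl]pentan-3-ol | C[C@@]1(CCO1)CC[C@H]([C@H](C)CO[Si](c2ccccc2)(c2ccccc2)C(C)(C)C)O | intermediate
14 | (3R,4R)-5-[tert-butyl(diphenyl)silyl]oxy-4-methyl-1-[(2S)-2-methyloxetan-2-yl]pentan-3-yl methanesulfonate | C[C@@]1(CCO1)CC[C@H]([C@H](C)CO[Si](c2ccccc2)(c2ccccc2)C(C)(C)C)OS(C)(=O)=O | intermediate
15 | 2,3-dimethylbut-2-ene | CC(C)=C(C)C | starting material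
16 | 2-hydroperoxy-2-methoxypropane (2-methoxyprop-2-yl hydroperoxide) | COC(C)(C)OO | intermediate
17 | tert-butyl-[(2R,3S)-3-(2-methoxypropan-2-ylperoxy)-2-methyl-5-[(2S)-2-methyloxetan-2-yl]pentoxy]-diphenylsilane | C[C@@]1(CCO1)CC[C@@H]([C@H](C)CO[Si](c2ccccc2)(c2ccccc2)C(C)(C)C)OOC(C)(C)OC | intermediate
18 | tert-butyl-[(2R,3S)-3-hydroperoxy-2-methyl-5-[(2S)-2-methyloxetan-2-yl]pentoxy]-diphenylsilane | C[C@@]1(CCO1)CC[C@@H]([C@H](C)CO[Si](c2ccccc2)(c2ccccc2)C(C)(C)C)OO | intermediate
19 | 2-[(3R,6S)-6-[(2R)-1-[tert-butyl(diphenyl)silyl]oxypropan-2-yl]-3-methyl-1,2-dioxan-3-yl]ethanol | OCC[C@@]1(C)CC[C@@H]([C@H](C)CO[Si](c2ccccc2)(c2ccccc2)C(C)(C)C)OO1 | intermediate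
20 | tert-butyl-[(2R)-2-[(3S,6R)-6-(2-iodoethyl)-6-methyl-1,2-dioxan-3-yl]propoxy]-diphenylsilane | ICC[C@@]1(C)CC[C@@H]([C@H](C)CO[Si](c2ccccc2)(c2ccccc2)C(C)(C)C)OO1 | intermediate
21 | geranyl bromide, (2E)-1-bromo-3,7-dimethylocta-2,6-diene | CC(C)=CCC/C(C)=C/CBr | starting material
22 | trimethyl-[(5E)-6,10-dimethylundeca-5,9-dien-1-ynyl]silane | CC(C)=CCC/C(C)=C/CCC#C[Si](C)(C)C | intermediate
23 | (5E)-6,10-dimethylundeca-5,9-dien-1-yne | CC(C)=CCC/C(C)=C/CCC#C | intermediate
24 | dimethyl-[(1E,5E)-2,6,10-trimethylundeca-1,5,9-trienyl]alane | CC(C)=CCC/C(C)=C/CC/C(C)=C/[Al](C)C | intermediate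
25 | (1E,5E)-1-iodo-2,6,10-trimethylundeca-1,5,9-triene | CC(C)=CCC/C(C)=C/CC/C(C)=C/I | intermediate
26 | tert-butyl-[(2R)-2-[(3S,6S)-6-methyl-6-[(3E,7E)-4,8,12-trimethyltrideca-3,7,11-trienyl]-1,2-dioxan-3-yl]propoxy]-diphenylsilane | CC(C)=CCC/C(C)=C/CC/C(C)=C/CC[C@@]1(C)CC[C@@H]([C@H](C)CO[Si](c2ccccc2)(c2ccccc2)C(C)(C)C)OO1 | intermediate
27 | (2R)-2-[(3S,6S)-6-methyl-6-[(3E,7E)-4,8,12-trimethyltrideca-3,7,11-trienyl]-1,2-dioxan-3-yl]propan-1-ol | CC(C)=CCC/C(C)=C/CC/C(C)=C/CC[C@@]1(C)CC[C@@H]([C@H](C)CO)OO1 | intermediate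
28 | (2S)-2-[(3S,6S)-6-methyl-6-[(3E,7E)-4,8,12-trimethyltrideca-3,7,11-trienyl]-1,2-dioxan-3-yl]propanal | CC(C)=CCC/C(C)=C/CC/C(C)=C/CC[C@@]1(C)CC[C@@H]([C@H](C)C=O)OO1 | intermediate
29 | (2S)-2-[(3S,6S)-6-methyl-6-[(3E,7E)-4,8,12-trimethyltrideca-3,7,11-trienyl]-1,2-dioxan-3-yl]propanoic acid | CC(C)=CCC/C(C)=C/CC/C(C)=C/CC[C@@]1(C)CC[C@@H]([C@H](C)C(=O)O)OO1 | target

**Step count**

Total step count: 19. Longest linear sequence: 15 steps (steps 1–7, 9–12 and 16–19); step 8 makes the peroxide reagent and steps 13–15 make the alkenyl iodide.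

**Steps most likely to fail, with fallbacks**

Step 11 (key step). The risk is ionisation of the Lewis-acid-bound oxetane at tertiary C6 before the hydroperoxide attacks, which would erode the configuration at C6 and open the way to elimination; acid-induced decomposition of the free secondary hydroperoxide is a second risk. The fallback reverses the order in which the two C–O bonds of the ring are made and sets out from mesylate 14. Opening of the oxetane with a large excess of anhydrous H2O2 in Et2O (TMSOTf, 0.2 equiv, −78 → 0 °C) should put the hydroperoxide on C6 with inversion, the high nucleophile concentration and low temperature favouring the bimolecular path, and give (2R,3R,6R)-1-[tert-butyl(diphenyl)silyl]oxy-6-hydroperoxy-8-hydroxy-2,6-dimethyloctan-3-yl methanesulfonate F1. Treatment with CsOH·H2O in DMF at 0 °C should then close the 1,2-dioxane by 6-exo-tet displacement of the C3 mesylate by the tertiary peroxide anion with inversion. The fallback comes back to the route at 19.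

Step 16. The risk is reductive cleavage of the O–O bond by low-valent nickel or at the manganese surface, attack of the transient C8 radical on the peroxide, or homocoupling of either iodide. The fallback is a two-electron, palladium-catalysed Negishi coupling in which the alkyl iodide is the electrophile; it sets out from 25 and 20. Iodine–lithium exchange on 25 (t-BuLi, 2 equiv, Et2O, −78 °C) and transmetalation with ZnCl2 in a separate flask should give [(1E,5E)-2,6,10-trimethylundeca-1,5,9-trienyl]zinc chloride F2. This is coupled with 20 using Pd2(dba)3, tricyclopentylphosphine and N-methylimidazole in THF/NMP at 60–80 °C; no metallic reductant and no free radical at C8 is involved, and the alkenylzinc halide is too mild to attack the peroxide. The fallback comes back to the route at 26.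

Step 9. The risk is that substitution at the β-branched secondary carbon is so slow that E2 elimination, participation of the oxetane oxygen or base-induced fragmentation of the peroxide product take over. The fallback replaces the slow room-temperature mesylate displacement by a fast low-temperature alkylation with a different electrophile class, and sets out from alcohol 13. Tf2O and 2,6-lutidine in CH2Cl2 at −78 °C should give (3R,4R)-5-[tert-butyl(diphenyl)silyl]oxy-4-methyl-1-[(2S)-2-methyloxetan-2-yl]pentan-3-yl trifluoromethanesulfonate F3, which is not stored but treated at once with the potassium salt of 16 (KOtBu, THF, −78 → −20 °C). Substitution with inversion should then outrun elimination and oxygen participation. The fallback comes back to the route at 17.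

**Further compounds**

F1 | step 11 | (2R,3R,6R)-1-[tert-butyl(diphenyl)silyl]oxy-6-hydroperoxy-8-hydroxy-2,6-dimethyloctan-3-yl methanesulfonate | OCC[C@](C)(OO)CC[C@H]([C@H](C)CO[Si](c1ccccc1)(c1ccccc1)C(C)(C)C)OS(C)(=O)=O
F2 | step 16 | [(1E,5E)-2,6,10-trimethylundeca-1,5,9-trienyl]zinc chloride | CC(C)=CCC/C(C)=C/CC/C(C)=C/[Zn]Cl
F3 | step 9 | (3R,4R)-5-[tert-butyl(diphenyl)silyl]oxy-4-methyl-1-[(2S)-2-methyloxetan-2-yl]pentan-3-yl trifluoromethanesulfonate | C[C@@]1(CCO1)CC[C@H]([C@H](C)CO[Si](c2ccccc2)(c2ccccc2)C(C)(C)C)OS(=O)(=O)C(F)(F)F
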